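The numbers in the tables come from a simulation on assumed constants.

**Two partners.** First end groups react with dissolved second end groups to give links and by-product, and that by-product takes further first end groups into side product. The next charge therefore hangs on this split.

- delta: first end groups 0.0050 M; solid second end groups 10 mM; run made earlier
- flask: first end groups 0.0050 M; solid second end groups 5.25 mM; time 5.0 min

- delta (time / s: links / %, first end groups / %): 10.0: 12, 87; 15.0: 19, 79; 25.0: 29, 67; 40.0: 43, 51; 50.0: 48, 38; 80.0: 58, 19; 90.0: 64, 21

(readings scatter by 2 percentage points)

- amount of links at 5.0 min, in percent of the first end groups charged
- the change that raises the amount of links at 5.0 min, in percent of the first end groups charged most ("none" if none brings more than 2 percentage points) (ochre / red / none)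
- amount of links at 5.0 min, in percent of the first end groups charged, after red

- solid second end groups is a solid; its amount is given per volume of the solution
- candidate steps: solid second end groups <-> second end groups; first end groups + by-product -> side product; first end groups + second end groups -> links + by-product
- at the start none of the solid second end groups is in solution

**Crossover level.** Call X the by-product, in percent of the first end groups charged, at which links and side product form equally fast. Near zero X, each by-product takes one first end group, so links and side product tie at 50%: that is our zero. For steady [second end groups], free by-product is X(1 − exp(−L/X)), which for moderate links L and side product V gives X ≈ L^2/(2V) − L/3. The last two delta readings average 61.0% links and 19.0% side product, so X reads 77.6%, within the scatter.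

**Our reckoning.** Once first end groups are consumed, links are the mean of the whole charge and the free by-product. Starting from the tie, this gives 68.4%, 72.7%, then 73.6% for this flask. That uses 3.68 mM of solid, less than the 5.25 mM charged.

**The change.** In the delta run, first end groups fall at 0.0139 /s by the first reading and 0.0168 /s by the fourth, so no dissolving lag shows and we expect little from ochre. Red doubles X, giving 79.3%, then 81.0%. We choose red.

The forecast gives 73%, red and 81%, holding that the near-saturated solution “makes solubility the control, not the dissolution coefficient”.

**Result.** The flask gives 74.5% links, and 81.9% after red, a gain of 7.4 percentage points against 0.14 points for ochre. Its [second end groups] stands at 95.9% of saturation at 0.500 min. X acts as a selectivity factor written as a level: by-product at 5.00 min is 49.2% of the charge, still below X.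

    solid second end groups ⇌ second end groups, rate k1*(cs1 - [second end groups]) while solid is left; crystals form when [second end groups] > cs1 (solubility = 0.850 mM, k = 1.30 /s)
    first end groups + by-product → side product (k = 3.60 /M/s)
    first end groups + second end groups → links + by-product (k = 18.0 /M/s)

**Second flask.** In the neighbour charged with 0.020 M first end groups, X falls to 19.4%, and one step of our reckoning from the tie gives 59.0% links, more than the 26.2% the solid can supply, so in that neighbour we expect links at the solid's cap, with first end groups left over. It gives 26.2% links, 26.2% side product and 47.5% first end groups left, with solid at 0%.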